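I start with the easy part: these flasks share their charges and differ in how those charges go in, so I reckon how long links sit before the reading.

    first end groups + second end groups → links (k1 = 38 M⁻¹ s⁻¹)
    first end groups + one-sided end groups → capped ends (k2 = 280 M⁻¹ s⁻¹)
    links ⇌ isomer of the product (K3 = 1.7, k3 = 0.0063 s⁻¹)
    first end groups + links → side product (k4 = 0.11 M⁻¹ s⁻¹)
    second end groups + protic impurity → quenched reagent (k5 = 24 M⁻¹ s⁻¹)

all flasks: one-sided end groups 2.55 mM; protic impurity 1.02 mM; time 3.0 min

| charge | first end groups | second end groups | remark |
|---|---|---|---|
| north-west | 0.051 M | 1.02 equiv (fed, over 2.5 min) | all else is in the flask from the start; the feed brings no volume worth counting |
| south-east | 0.051 M | 1.02 equiv | everything together at the start |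
| north-east | 0.051 M (fed, over 2.5 min) | 1.02 equiv | all else is in the flask from the start; the feed brings no volume worth counting |

- percent here means first end groups units held: one side product counts as two
- run time (north-west): 3.0 min

* the flask that comes out highest in amount of links, in percent of the first end groups charged, or "all alike" when all lie within 1.5 percentage points (north-west / south-east / north-east / all alike)
* links at the end, in percent of the first end groups charged, north-west
* links at the end, in percent of the first end groups charged, south-east
* links at the end, in percent of the first end groups charged, north-east

Links are the kinetic product and the isomer of the product the thermodynamic one, and the pair relaxes with a single time constant. I carry its relaxation rate λ, the forward constant plus the backward constant, 0.600 min⁻¹. A batch of links of age t keeps a share φ as links: φ falls from whole towards 37.0%, and the excess above that decays as exp(−λt).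

Now I follow one first end group through its forks. One-sided end groups react 7.37 times as fast per encounter as second end groups, so I book their whole charge as capped, 5.00% of the first end groups. That leaves a pool of 95.0%. A link reacts with a first end group at 0.00289 of the coupling constant, so I drop this side step for now.

In south-east, coupling has a half-life of 0.35 s, far shorter than the run. Its links therefore count as born at zero, φ is 47.4%, and the flask gives 45.1%.

The feed lasts 400 lifetimes of first end groups in north-east and 290 lifetimes of second end groups in north-west, each lifetime reckoned against everything charged, so in these two flasks births follow the feed. Ages then spread evenly from 0.500 min to 3.0 min, and averaging the exponential gives φ = 61.2%. For north-east that means 58.1%.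

The weak link is north-west, where first end groups wait beside links. In north-west I let first end groups fall linearly over the feed while links rise linearly to an estimated 66.2%. Their product then averages one part in 6 of charge times peak, and each side product counts as two first end units. The side loss is 18.6%, so north-west gives 46.8%, and north-east comes highest.

The forecast names north-east, with 46.7% for north-west, 45% for south-east and 58.9% for north-east, above my north-east figure, and argues that “Feeding first end groups keeps them scarce”.

The simulation gives 46.8% for north-west, 44.7% for south-east and 58.5% for north-east, so north-east is highest. North-west's side product reads 15.9%, less than my 18.6%.

Now take south-east again, read at 5.0 min with every amount held. Capped ends stand at 5.00% and side product at 1.06%. The same λ gives φ = 40.2%, and the same pool gives 38.2%. The flask reads 37.8%.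

(The rate constants were set for the occasion; no experiment stands behind them.)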